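**Retrosynthetic overview**

1. Numbering used here: lactone C=O is C1, enoate C2=C3, N–CH is C5, spiro carbon C9, cyclopentane CH C13, CHMe C14, carbinol C17, C–Cl C19, OCH2 C21. The macrolactone is opened at O–C1 (Shiina closure, last ring). C16–C17 is cut to terminal alkyne 20 plus enal 25 (Zn–ProPhenol alkynylation, then Lindlar reduction for the 15Z alkene). The E-chloroalkene comes geometry-locked from chlorolactone 22.
2. The dehydropiperidine ring (N, NCH2, C2, C3, C4, C5) comes from N-alkylation with a bromomethyl acrylate and ring-closing metathesis.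
3. Key disconnection: the C8–C9 bond of the piperidine, together with C9–N. An intramolecular Mannich spirocyclisation joins amine 11 (C5 stereocentre, masked C7 ketone, C8 methyl) to the stereorandom ketone 5 (C14 from the chiral pool). The temporary C7 carbonyl is then removed.
4. Enabling feature: C9, the spiro atom shared by the cyclopentane and the piperidine, carries the nitrogen, so it can be the iminium carbon of a cyclopentanone. C8 is the ring CH2 next to it and C7 can be a carbonyl, so N–C9–C8–C7=O is a Mannich retron. C13, the cyclopentane CH next to C9, is α to that iminium and epimerises, so it is set in the same event.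
5. Ring order: cyclopentane (bought in with 3), then piperidine (step 8), then dehydropiperidine (step 11), then the 15-membered lactone (step 20).

Key step: step 8

Assumption: compounds 1, 3, 6, 8, 17 and 21 are taken as commercially available.
Assumption: (R,R)-ProPhenol is taken as the ligand enantiomer that directs the alkynylzinc to the Re face of enal 25; if a trial addition shows the opposite sense, the (S,S)-ligand is used in the same step.

**Route**

Step 1
Reactants: 1 (R)-4-(trimethylsilyl)but-3-yn-2-ol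
Product: 2 (R)-4-(trimethylsilyl)but-3-yn-2-yl methanesulfonate
Conditions: MsCl, Et3N, CH2Cl2, 0 °C
Reagents that add atoms: methanesulfonyl chloride, CS(=O)(=O)Cl
Why: Mesylation takes place at oxygen, so the carbinol configuration is retained and a good leaving group is installed.

Step 2
Reactants: 3 allyl 2-oxocyclopentane-1-carboxylate; 2 (R)-4-(trimethylsilyl)but-3-yn-2-yl methanesulfonate
Product: 4 allyl 2-oxo-1-[(R)-4-(trimethylsilyl)but-3-yn-2-yl]cyclopentane-1-carboxylate (both epimers at the ring carbon)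
Conditions: NaH, DMF, 0 °C; then 2, 50 °C
Reagents that add atoms: none
Why: SN2 C-alkylation of the soft β-keto ester enolate at the secondary propargylic sulfonate should proceed with inversion and so set the methyl-bearing stereocentre, the silyl cap disfavouring attack at the alkyne terminus; the ring carbon forms as a mixture, which does not matter.

Step 3
Reactants: 4 allyl 2-oxo-1-[(R)-4-(trimethylsilyl)but-3-yn-2-yl]cyclopentane-1-carboxylate
Product: 5 2-[(R)-4-(trimethylsilyl)but-3-yn-2-yl]cyclopentan-1-one (both epimers at ring C2)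
Conditions: Pd(OAc)2 (5 mol %), PPh3, HCO2H, Et3N, THF, 40 °C
Reagents that add atoms: none
Why: In this Tsuji deallylation–decarboxylation, zerovalent palladium ionises the allyl ester, formate reduces the π-allyl complex to propene and the β-keto acid loses CO2 under neutral conditions that leave the propargylic stereocentre untouched.

Step 4
Reactants: 6 ethyl 2-(2-methyl-1,3-dioxolan-2-yl)acetate
Product: 7 2-(2-methyl-1,3-dioxolan-2-yl)acetaldehyde
Conditions: i-Bu2AlH (1.05 equiv), CH2Cl2, −78 °C; Rochelle salt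
Reagents that add atoms: none
Why: Partial ester reduction at −78 °C stops at the aldehyde because the tetrahedral aluminium hemiacetal survives until work-up.

Step 5
Reactants: 7 2-(2-methyl-1,3-dioxolan-2-yl)acetaldehyde; 8 (R)-2-methylpropane-2-sulfinamide
Product: 9 (R,E)-2-methyl-N-[2-(2-methyl-1,3-dioxolan-2-yl)ethylidene]propane-2-sulfinamide
Conditions: Ti(OEt)4, THF, rt
Reagents that add atoms: none
Why: Ellman condensation of an aldehyde with tert-butanesulfinamide gives the E-sulfinyl aldimine, Ti(OEt)4 acting as Lewis acid and water scavenger without harming the ketal.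

Step 6
Reactants: 9 (R,E)-2-methyl-N-[2-(2-methyl-1,3-dioxolan-2-yl)ethylidene]propane-2-sulfinamide
Product: 10 (R)-2-methyl-N-[(S)-1-(2-methyl-1,3-dioxolan-2-yl)pent-4-en-2-yl]propane-2-sulfinamide
Conditions: allylMgBr, CH2Cl2, −78 °C
Reagents that add atoms: allylmagnesium bromide, C=CC[Mg]Br
Why: In this Ellman allylation the Grignard reagent reacts in CH2Cl2 through a six-membered chair with magnesium on the sulfinyl oxygen, so allyl is delivered to one face of the aldimine and the (S)-configured amine carbon (the future C5) is set by the auxiliary.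

Step 7
Reactants: 10 (R)-2-methyl-N-[(S)-1-(2-methyl-1,3-dioxolan-2-yl)pent-4-en-2-yl]propane-2-sulfinamide
Product: 11 (S)-1-(2-methyl-1,3-dioxolan-2-yl)pent-4-en-2-amine
Conditions: HCl (4 M in dioxane, 2 equiv), MeOH, 0 °C, 20 min; aq. K2CO3
Reagents that add atoms: none
Why: Acidic methanolysis cleaves the S–N bond of a sulfinamide within minutes at 0 °C, conditions short and dry enough to leave the ketone dioxolane in place, and the carbon stereocentre is not involved.

Step 8
Reactants: 11 (S)-1-(2-methyl-1,3-dioxolan-2-yl)pent-4-en-2-amine; 5 2-[(R)-4-(trimethylsilyl)but-3-yn-2-yl]cyclopentan-1-one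
Product: 14 (1R,5S,7S)-7-allyl-1-[(R)-4-(trimethylsilyl)but-3-yn-2-yl]-6-azaspiro[4.5]decan-9-one, via ketimine 12 (not isolated), via spiro ketal 13 (not isolated)
Conditions: 4 Å MS, toluene, 80 °C; TsOH (1.5 equiv), 80 °C; then 2 M HCl, THF, 40 °C; NaOH work-up
Reagents that add atoms: water, O
Why: Condensation gives ketimine 12; TsOH protonates it and opens the dioxolane to a 2-hydroxyethyl enol ether whose terminal carbon (the methyl carbon of the masked ketone) attacks the iminium carbon in an intramolecular Mannich reaction, after which the dioxolane re-closes to 13, the cyclisation type known for β-amino ketals with aldehydes and cyclic ketones. The piperidine closes in a 6-endo-trig mode at the iminium (enol-endo) through a chair in which the allyl group on the amine carbon is equatorial and the nitrogen substituent of the E-iminium lies anti to the branched α-carbon of the cyclopentane. The spiro carbon is therefore set by the amine stereocentre across nitrogen (allyl cis to the cyclopentane CH on the piperidine), and the new C–C bond forms anti to the side chain on the neighbouring ring carbon, which places nitrogen cis to that side chain. Because this ring carbon is α to the iminium carbon, its two epimers should interconvert through the enamine faster than they cyclise, so the stereorandom ketone 5 is funnelled into one diastereomer (dynamic kinetic resolution), while the methyl-bearing propargylic stereocentre is not acidic and is carried unchanged. The selectivity needed is diastereofacial (one iminium face, one epimer of the ring carbon); it is secured by the equatorial preference of the allyl group and the anti approach, and reversibility of the Mannich step should let minor isomers drain to the same product, which carries the allyl group and the more substituted ring carbon equatorial. Aqueous HCl then unmasks the temporary ketone.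

Step 9
Reactants: 14 (1R,5S,7S)-7-allyl-1-[(R)-4-(trimethylsilyl)but-3-yn-2-yl]-6-azaspiro[4.5]decan-9-one
Product: 16 (1R,5S,7R)-7-allyl-1-[(R)-4-(trimethylsilyl)but-3-yn-2-yl]-6-azaspiro[4.5]decane, via tosylhydrazone 15 (not isolated)
Conditions: TsNHNH2, MeOH, 50 °C; then catecholborane, CHCl3, 0 °C to rt; NaOAc·3H2O, reflux
Reagents that add atoms: none
Why: In this Caglioti–Kabalka deoxygenation, hydride adds to the C=N bond of the unhindered hydrazone, acetate triggers loss of sulfinate and the diazene expels N2, which removes the temporary carbonyl under conditions that spare the alkene, the silyl alkyne and all stereocentres.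

Step 10
Reactants: 16 (1R,5S,7R)-7-allyl-1-[(R)-4-(trimethylsilyl)but-3-yn-2-yl]-6-azaspiro[4.5]decane; 17 methyl 2-(bromomethyl)acrylate
Product: 18 methyl 2-{[(1R,5S,7R)-7-allyl-1-[(R)-4-(trimethylsilyl)but-3-yn-2-yl]-6-azaspiro[4.5]decan-6-yl]methyl}acrylate
Conditions: K2CO3, MeCN, 40 °C
Reagents that add atoms: none
Why: N-Alkylation of the hindered secondary amine should succeed because the 2-(bromomethyl)acrylate is a doubly activated allylic electrophile that reacts by SN2 or addition–elimination.

Step 11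
Reactants: 18 methyl 2-{[(1R,5S,7R)-7-allyl-1-[(R)-4-(trimethylsilyl)but-3-yn-2-yl]-6-azaspiro[4.5]decan-6-yl]methyl}acrylate
Product: 19 methyl (1S,2R,9a'R)-2-[(R)-4-(trimethylsilyl)but-3-yn-2-yl]-1',4',7',8',9',9a'-hexahydrospiro[cyclopentane-1,6'-quinolizine]-3'-carboxylate
Conditions: TsOH·H2O (1.1 equiv), second-generation Grubbs catalyst (10 mol %), CH2Cl2, 40 °C; aq. NaHCO3
Reagents that add atoms: none
Why: Ring-closing metathesis of the allyl group with the 1,1-disubstituted acrylate closes the six-membered enoate ring with loss of ethene, the amine being protonated to protect the ruthenium carbene and the silyl-capped alkyne staying inert.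

Step 12
Reactants: 19 methyl (1S,2R,9a'R)-2-[(R)-4-(trimethylsilyl)but-3-yn-2-yl]-1',4',7',8',9',9a'-hexahydrospiro[cyclopentane-1,6'-quinolizine]-3'-carboxylate
Product: 20 methyl (1S,2R,9a'R)-2-[(R)-but-3-yn-2-yl]-1',4',7',8',9',9a'-hexahydrospiro[cyclopentane-1,6'-quinolizine]-3'-carboxylate
Conditions: K2CO3 (cat.), MeOH, rt
Reagents that add atoms: none
Why: Methanolysis of the C(sp)–Si bond frees the terminal alkyne, and with a methyl ester in methanol no transesterification product can arise.

Step 13
Reactants: 21 dihydro-2H-pyran-2,4(3H)-dione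
Product: 22 4-chloro-5,6-dihydro-2H-pyran-2-one
Conditions: (COCl)2, DMF (cat.), CH2Cl2, 0 °C to rt
Reagents that add atoms: oxalyl chloride, ClC(=O)C(Cl)=O
Why: Vilsmeier-type chlorination converts the enol of the vinylogous acid into the vinyl chloride, and the ring fixes the carbonyl carbon and the ring CH2 cis across the new chloroalkene, which is the geometry the target needs.

Step 14
Reactants: 22 4-chloro-5,6-dihydro-2H-pyran-2-one
Product: 23 (E)-3-chloro-5-hydroxy-N-methoxy-N-methylpent-2-enamide
Conditions: MeNH(OMe)·HCl, AlMe3, CH2Cl2, 0 °C; Rochelle salt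
Reagents that add atoms: N,O-dimethylhydroxylamine hydrochloride, Cl.CNOC
Why: Weinreb aminolysis of the lactone with the aluminium amide attacks the acyl carbon and opens the ring without touching the double bond, so the ring-defined alkene geometry is carried into the open chain.

Step 15
Reactants: 23 (E)-3-chloro-5-hydroxy-N-methoxy-N-methylpent-2-enamide
Product: 24 (E)-5-[(tert-butyldimethylsilyl)oxy]-3-chloro-N-methoxy-N-methylpent-2-enamide
Conditions: TBSCl, imidazole, CH2Cl2, 0 °C
Reagents that add atoms: tert-butyldimethylsilyl chloride, CC(C)(C)[Si](C)(C)Cl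
Why: Silylation of the primary alcohol blocks relactonisation and is run at once on the crude hydroxy amide.

Step 16
Reactants: 24 (E)-5-[(tert-butyldimethylsilyl)oxy]-3-chloro-N-methoxy-N-methylpent-2-enamide
Product: 25 (E)-5-[(tert-butyldimethylsilyl)oxy]-3-chloropent-2-enal
Conditions: i-Bu2AlH, THF, −78 °C
Reagents that add atoms: none
Why: Weinreb amide reduction stops at the aldehyde through the chelated aluminium hemiaminal, and 1,2-hydride delivery at −78 °C leaves the chloroalkene and its geometry intact.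

Step 17
Reactants: 20 methyl (1S,2R,9a'R)-2-[(R)-but-3-yn-2-yl]-1',4',7',8',9',9a'-hexahydrospiro[cyclopentane-1,6'-quinolizine]-3'-carboxylate; 25 (E)-5-[(tert-butyldimethylsilyl)oxy]-3-chloropent-2-enal
Product: 26 methyl (1S,2R,9a'R)-2-[(2R,5S,6E)-9-[(tert-butyldimethylsilyl)oxy]-7-chloro-5-hydroxynon-6-en-3-yn-2-yl]-1',4',7',8',9',9a'-hexahydrospiro[cyclopentane-1,6'-quinolizine]-3'-carboxylate
Conditions: (R,R)-ProPhenol (20 mol %), Me2Zn (3 equiv), Ph3P=O (40 mol %), toluene, 0–4 °C; aq. NH4Cl
Reagents that add atoms: none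
Why: In this Zn–ProPhenol alkynylation of an enal, the dinuclear zinc complex binds the aldehyde and delivers the alkynylzinc formed from 20 to the Re face, which sets the carbinol in the spatial arrangement of the target (S descriptor at the enynol stage) under conditions the ester and the amine tolerate.

Step 18
Reactants: 26 methyl (1S,2R,9a'R)-2-[(2R,5S,6E)-9-[(tert-butyldimethylsilyl)oxy]-7-chloro-5-hydroxynon-6-en-3-yn-2-yl]-1',4',7',8',9',9a'-hexahydrospiro[cyclopentane-1,6'-quinolizine]-3'-carboxylate
Product: 27 methyl (1S,2R,9a'R)-2-[(2S,3Z,5R,6E)-9-[(tert-butyldimethylsilyl)oxy]-7-chloro-5-hydroxynona-3,6-dien-2-yl]-1',4',7',8',9',9a'-hexahydrospiro[cyclopentane-1,6'-quinolizine]-3'-carboxylate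
Conditions: H2 (1 atm), Pd/CaCO3 poisoned with Pb(OAc)2 (Lindlar catalyst), quinoline, EtOAc, rt
Reagents that add atoms: none
Why: Lindlar semi-hydrogenation adds H2 syn to the alkyne and stops at the Z-alkene, the poisoned catalyst being expected to spare the vinyl chloride and the trisubstituted enoate.

Step 19
Reactants: 27 methyl (1S,2R,9a'R)-2-[(2S,3Z,5R,6E)-9-[(tert-butyldimethylsilyl)oxy]-7-chloro-5-hydroxynona-3,6-dien-2-yl]-1',4',7',8',9',9a'-hexahydrospiro[cyclopentane-1,6'-quinolizine]-3'-carboxylate
Product: 29 (1S,2R,9a'R)-2-[(2S,3Z,5R,6E)-7-chloro-5,9-dihydroxynona-3,6-dien-2-yl]-1',4',7',8',9',9a'-hexahydrospiro[cyclopentane-1,6'-quinolizine]-3'-carboxylic acid, via diol ester 28 (not isolated)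
Conditions: Bu4NF, THF, 0 °C; then LiOH, THF/MeOH/H2O, rt; 1 M HCl to pH 7
Reagents that add atoms: lithium hydroxide, [Li+].[OH-]
Why: Fluoride desilylation followed by saponification in the same flask frees the primary alcohol and the acid under basic conditions, which avoids ionisation of the doubly allylic carbinol.

Step 20
Reactants: 29 (1S,2R,9a'R)-2-[(2S,3Z,5R,6E)-7-chloro-5,9-dihydroxynona-3,6-dien-2-yl]-1',4',7',8',9',9a'-hexahydrospiro[cyclopentane-1,6'-quinolizine]-3'-carboxylic acid
Product: 30 target macrolactone CNP0129639.4 (5R,9S,13R,14S,17R; 15Z,18E in the numbering of the overview)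
Conditions: MNBA (2-methyl-6-nitrobenzoic anhydride), DMAP, CH2Cl2 (1 mM), rt, slow addition
Reagents that add atoms: none
Why: In this Shiina macrolactonisation the mixed anhydride is attacked, under DMAP catalysis and high dilution, by the unhindered primary hydroxyl to close the 15-membered ring, whereas the secondary doubly allylic hydroxyl would have to close a strained 11-membered ring and should stay free.

**Compound list**

1 | (R)-4-(trimethylsilyl)but-3-yn-2-ol | C[C@@H](O)C#C[Si](C)(C)C | starting material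
2 | (R)-4-(trimethylsilyl)but-3-yn-2-yl methanesulfonate | C[C@@H](OS(C)(=O)=O)C#C[Si](C)(C)C | intermediate
3 | allyl 2-oxocyclopentane-1-carboxylate | C=CCOC(=O)C1CCCC1=O | starting material
4 | allyl 2-oxo-1-[(R)-4-(trimethylsilyl)but-3-yn-2-yl]cyclopentane-1-carboxylate (ring epimers) | C=CCOC(=O)C1(CCCC1=O)[C@@H](C)C#C[Si](C)(C)C | intermediate
5 | 2-[(R)-4-(trimethylsilyl)but-3-yn-2-yl]cyclopentan-1-one (ring epimers) | O=C1CCCC1[C@@H](C)C#C[Si](C)(C)C | intermediate
6 | ethyl 2-(2-methyl-1,3-dioxolan-2-yl)acetate | CCOC(=O)CC1(C)OCCO1 | starting material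
7 | 2-(2-methyl-1,3-dioxolan-2-yl)acetaldehyde | O=CCC1(C)OCCO1 | intermediate
8 | (R)-2-methylpropane-2-sulfinamide | CC(C)(C)[S@@](=O)N | starting material
9 | (R,E)-2-methyl-N-[2-(2-methyl-1,3-dioxolan-2-yl)ethylidene]propane-2-sulfinamide | CC(C)(C)[S@@](=O)/N=C/CC1(C)OCCO1 | intermediate
10 | (R)-2-methyl-N-[(S)-1-(2-methyl-1,3-dioxolan-2-yl)pent-4-en-2-yl]propane-2-sulfinamide | CC(C)(C)[S@@](=O)N[C@@H](CC=C)CC1(C)OCCO1 | intermediate
11 | (S)-1-(2-methyl-1,3-dioxolan-2-yl)pent-4-en-2-amine | C=CC[C@H](N)CC1(C)OCCO1 | intermediate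
12 | ketimine of 5 with amine 11 (E/Z and ring-epimer mixture) | C=CC[C@@H](CC1(C)OCCO1)N=C2CCCC2[C@@H](C)C#C[Si](C)(C)C | intermediate
13 | dioxolane ketal of 14 (9,9-ethylenedioxy compound) | C=CC[C@H]1CC2(OCCO2)C[C@]3(CCC[C@@H]3[C@@H](C)C#C[Si](C)(C)C)N1 | intermediate
14 | (1R,5S,7S)-7-allyl-1-[(R)-4-(trimethylsilyl)but-3-yn-2-yl]-6-azaspiro[4.5]decan-9-one | C=CC[C@H]1CC(=O)C[C@]2(CCC[C@@H]2[C@@H](C)C#C[Si](C)(C)C)N1 | intermediate
15 | 4-methylbenzenesulfonohydrazone of 14 | C=CC[C@H]1CC(=NNS(=O)(=O)c2ccc(C)cc2)C[C@]3(CCC[C@@H]3[C@@H](C)C#C[Si](C)(C)C)N1 | intermediate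
16 | (1R,5S,7R)-7-allyl-1-[(R)-4-(trimethylsilyl)but-3-yn-2-yl]-6-azaspiro[4.5]decane | C=CC[C@H]1CCC[C@]2(CCC[C@@H]2[C@@H](C)C#C[Si](C)(C)C)N1 | intermediate
17 | methyl 2-(bromomethyl)acrylate | C=C(CBr)C(=O)OC | starting material
18 | methyl 2-{[(1R,5S,7R)-7-allyl-1-[(R)-4-(trimethylsilyl)but-3-yn-2-yl]-6-azaspiro[4.5]decan-6-yl]methyl}acrylate | C=CC[C@H]1CCC[C@]2(CCC[C@@H]2[C@@H](C)C#C[Si](C)(C)C)N1CC(=C)C(=O)OC | intermediate
19 | methyl (1S,2R,9a'R)-2-[(R)-4-(trimethylsilyl)but-3-yn-2-yl]-1',4',7',8',9',9a'-hexahydrospiro[cyclopentane-1,6'-quinolizine]-3'-carboxylate | COC(=O)C1=CC[C@H]2CCC[C@]3(CCC[C@@H]3[C@@H](C)C#C[Si](C)(C)C)N2C1 | intermediate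
20 | methyl (1S,2R,9a'R)-2-[(R)-but-3-yn-2-yl]-1',4',7',8',9',9a'-hexahydrospiro[cyclopentane-1,6'-quinolizine]-3'-carboxylate | COC(=O)C1=CC[C@H]2CCC[C@]3(CCC[C@@H]3[C@@H](C)C#C)N2C1 | intermediate
21 | dihydro-2H-pyran-2,4(3H)-dione | O=C1CCOC(=O)C1 | starting material
22 | 4-chloro-5,6-dihydro-2H-pyran-2-one | O=C1C=C(Cl)CCO1 | intermediate
23 | (E)-3-chloro-5-hydroxy-N-methoxy-N-methylpent-2-enamide | CON(C)C(=O)/C=C(/Cl)CCO | intermediate
24 | (E)-5-[(tert-butyldimethylsilyl)oxy]-3-chloro-N-methoxy-N-methylpent-2-enamide | CON(C)C(=O)/C=C(/Cl)CCO[Si](C)(C)C(C)(C)C | intermediate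
25 | (E)-5-[(tert-butyldimethylsilyl)oxy]-3-chloropent-2-enal | O=C/C=C(/Cl)CCO[Si](C)(C)C(C)(C)C | intermediate
26 | methyl (1S,2R,9a'R)-2-[(2R,5S,6E)-9-[(tert-butyldimethylsilyl)oxy]-7-chloro-5-hydroxynon-6-en-3-yn-2-yl]-1',4',7',8',9',9a'-hexahydrospiro[cyclopentane-1,6'-quinolizine]-3'-carboxylate | COC(=O)C1=CC[C@H]2CCC[C@]3(CCC[C@@H]3[C@@H](C)C#C[C@@H](O)/C=C(/Cl)CCO[Si](C)(C)C(C)(C)C)N2C1 | intermediate
27 | methyl (1S,2R,9a'R)-2-[(2S,3Z,5R,6E)-9-[(tert-butyldimethylsilyl)oxy]-7-chloro-5-hydroxynona-3,6-dien-2-yl]-1',4',7',8',9',9a'-hexahydrospiro[cyclopentane-1,6'-quinolizine]-3'-carboxylate | COC(=O)C1=CC[C@H]2CCC[C@]3(CCC[C@@H]3[C@@H](C)/C=C\[C@@H](O)/C=C(/Cl)CCO[Si](C)(C)C(C)(C)C)N2C1 | intermediate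
28 | methyl (1S,2R,9a'R)-2-[(2S,3Z,5R,6E)-7-chloro-5,9-dihydroxynona-3,6-dien-2-yl]-1',4',7',8',9',9a'-hexahydrospiro[cyclopentane-1,6'-quinolizine]-3'-carboxylate | COC(=O)C1=CC[C@H]2CCC[C@]3(CCC[C@@H]3[C@@H](C)/C=C\[C@@H](O)/C=C(/Cl)CCO)N2C1 | intermediate
29 | (1S,2R,9a'R)-2-[(2S,3Z,5R,6E)-7-chloro-5,9-dihydroxynona-3,6-dien-2-yl]-1',4',7',8',9',9a'-hexahydrospiro[cyclopentane-1,6'-quinolizine]-3'-carboxylic acid | OC(=O)C1=CC[C@H]2CCC[C@]3(CCC[C@@H]3[C@@H](C)/C=C\[C@@H](O)/C=C(/Cl)CCO)N2C1 | intermediate
30 | target macrolactone CNP0129639.4 (5R,9S,13R,14S,17R; 15Z,18E) | C[C@H]1/C=C\[C@@H](O)/C=C(/Cl)CCOC(=O)C2=CC[C@H]3CCC[C@]4(CCC[C@H]14)N3C2 | target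

**Step count**

Total: 20 steps. Longest linear sequence: 13 steps (6 → 7 → 9 → 10 → 11 → 14 → 16 → 18 → 19 → 20 → 26 → 27 → 29 → 30; steps 4–12 and 17–20).

**Steps most likely to fail, with fallbacks**

Step 8. Risk: the ring carbon next to the iminium may not equilibrate fast enough relative to C–C bond formation, or the hindered ketimine may revert instead of cyclising, so diastereocontrol at the spiro centre is eroded. Fallback (sets out from ketone 5 with sulfinamide 8, returns at amine 16): the C–C bond at the spiro carbon is made intermolecularly under auxiliary control and the piperidine is then closed at nitrogen. Condensation of 5 with 8 (Ti(OEt)4, THF, 65 °C) gives the (R)-N-sulfinyl ketimine F1. Addition of pent-4-enyllithium in the presence of AlMe3 (toluene, −78 °C), anti to the ring substituent and through the chelated Ellman transition state, gives the quaternary sulfinamide F2, with chromatographic removal of the minor diastereomer. Cross-metathesis with methyl acrylate (second-generation Hoveyda–Grubbs catalyst) gives the enoate F3. HCl/MeOH followed by K2CO3 removes the sulfinyl group, and the free amine closes by reversible intramolecular aza-Michael addition to the equatorial piperidine ester F4. i-Bu2AlH at −78 °C gives the aldehyde F5, which is methylenated at once (Ph3P=CH2) to give 16.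

Step 2. Risk: E2 elimination and O-alkylation may compete, and partial ionisation of the propargylic sulfonate would lower stereochemical fidelity at the methyl-bearing carbon. Fallback (sets out from β-keto ester 3, returns at ketone 5): the stereocentre is installed with an α-triflyloxy ester, a far better SN2 electrophile, and the alkyne is built afterwards. The sodium enolate of 3 is alkylated with commercial ethyl (R)-2-(trifluoromethylsulfonyloxy)propanoate (inversion) to give the diester F6. Pd(OAc)2/PPh3/HCO2H/Et3N gives the keto ester F7. Ethylene glycol/TsOH gives the ketal ester F8. i-Bu2AlH at −78 °C gives the aldehyde F9. Ohira–Bestmann homologation (dimethyl (1-diazo-2-oxopropyl)phosphonate, K2CO3, MeOH, 0 °C) gives the alkyne F10. LiHMDS/TMSCl gives the silyl alkyne F11, and aqueous HCl in acetone returns 5.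

Step 17. Risk: the Lewis-basic amine and ester of 20 may compete for the zinc catalyst, giving slow addition or poor facial selectivity at the carbinol carbon. Fallback (sets out from alkyne 20 and Weinreb amide 24, returns at 26): C–C bond formation and stereocontrol are separated. Deprotonation of 20 with LiHMDS (THF, −78 °C) and addition to 24 gives the ynone F12. Reduction with (S)-2-methyl-CBS-oxazaborolidine and catecholborane at −78 °C, in which the alkenyl arm with its cis substituent is expected to act as the large group and the alkynyl arm as the small one, gives 26.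

**Further compounds**

F1 | step 8 | (R)-2-methyl-N-{2-[(R)-4-(trimethylsilyl)but-3-yn-2-yl]cyclopentylidene}propane-2-sulfinamide | CC(C)(C)[S@@](=O)N=C1CCCC1[C@@H](C)C#C[Si](C)(C)C
F2 | step 8 | (R)-2-methyl-N-{(1R,2R)-1-(pent-4-en-1-yl)-2-[(R)-4-(trimethylsilyl)but-3-yn-2-yl]cyclopentyl}propane-2-sulfinamide | CC(C)(C)[S@@](=O)N[C@]1(CCCC=C)CCC[C@@H]1[C@@H](C)C#C[Si](C)(C)C
F3 | step 8 | methyl (E)-6-{(1S,2R)-1-[(R)-tert-butylsulfinylamino]-2-[(R)-4-(trimethylsilyl)but-3-yn-2-yl]cyclopentyl}hex-2-enoate | CC(C)(C)[S@@](=O)N[C@]1(CCC/C=C/C(=O)OC)CCC[C@@H]1[C@@H](C)C#C[Si](C)(C)C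
F4 | step 8 | methyl 2-{(1R,5S,7R)-1-[(R)-4-(trimethylsilyl)but-3-yn-2-yl]-6-azaspiro[4.5]decan-7-yl}acetate | COC(=O)C[C@H]1CCC[C@]2(CCC[C@@H]2[C@@H](C)C#C[Si](C)(C)C)N1
F5 | step 8 | 2-{(1R,5S,7R)-1-[(R)-4-(trimethylsilyl)but-3-yn-2-yl]-6-azaspiro[4.5]decan-7-yl}acetaldehyde | O=CC[C@H]1CCC[C@]2(CCC[C@@H]2[C@@H](C)C#C[Si](C)(C)C)N1
F6 | step 2 | allyl 1-[(R)-1-ethoxy-1-oxopropan-2-yl]-2-oxocyclopentane-1-carboxylate (ring epimers) | C=CCOC(=O)C1(CCCC1=O)[C@@H](C)C(=O)OCC
F7 | step 2 | ethyl (R)-2-(2-oxocyclopentyl)propanoate (ring epimers) | O=C1CCCC1[C@@H](C)C(=O)OCC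
F8 | step 2 | ethyl (R)-2-(1,4-dioxaspiro[4.4]nonan-6-yl)propanoate (ring epimers) | O1CCOC12CCCC2[C@@H](C)C(=O)OCC
F9 | step 2 | (R)-2-(1,4-dioxaspiro[4.4]nonan-6-yl)propanal (ring epimers) | O1CCOC12CCCC2[C@@H](C)C=O
F10 | step 2 | 6-[(R)-but-3-yn-2-yl]-1,4-dioxaspiro[4.4]nonane (ring epimers) | O1CCOC12CCCC2[C@@H](C)C#C
F11 | step 2 | 6-[(R)-4-(trimethylsilyl)but-3-yn-2-yl]-1,4-dioxaspiro[4.4]nonane (ring epimers) | O1CCOC12CCCC2[C@@H](C)C#C[Si](C)(C)C
F12 | step 17 | methyl (1S,2R,9a'R)-2-[(2R,6E)-9-[(tert-butyldimethylsilyl)oxy]-7-chloro-5-oxonon-6-en-3-yn-2-yl]-1',4',7',8',9',9a'-hexahydrospiro[cyclopentane-1,6'-quinolizine]-3'-carboxylate | COC(=O)C1=CC[C@H]2CCC[C@]3(CCC[C@@H]3[C@@H](C)C#CC(=O)/C=C(/Cl)CCO[Si](C)(C)C(C)(C)C)N2C1
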